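Its constants were drawn at random within sensible limits, and the outcome is calculated.

For a late reading of this two-phase flask, the concentration to reckon is that of the reagent in the reaction phase, written B.

    reagent in the reaction phase ⇌ reagent in the second phase, rate k1*([reagent in the reaction phase] - [reagent in the second phase]/K1) per volume of the first phase (K1 = 2.9, k1 = 4.2 × 10⁻⁴ /s)
    starting material + reagent in the reaction phase ⇌ target (K2 = 11 /M, k2 = 0.045 /M/s)
    target ⇌ product in the second phase, rate k3*([target] - [product in the second phase]/K3) per volume of the first phase (K3 = 25, k3 = 1.3 × 10⁻⁴ /s)
    target → decomposed product (k4 = 7.4 × 10⁻⁵ /s)
    target ⇌ isomer of the product (K5 = 9.4, k5 = 2.1 × 10⁻⁴ /s)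
starting material 0.20 M; reagent in the second phase 0.400 M; time 4.0 h; volume of the second phase over the first 2.0
- what is said of target includes product in the second phase
- in the second phase: reagent in the second phase, product in the second phase; everything else is in the first
- charges count per volume of the first phase; a concentration in a rate is the amount of a species over the volume of its own phase; every rate counts per litre of the first phase
- run time (flask): 4.0 h
- how much target and product in the second phase together there is at 4.0 h, in percent of the starting material charged
- part of the starting material charged that has reacted at 4.0 h

The reckoning by hand comes first. With the concentrations as charged, the forward addition alone uses B with a half-life of 1.3 min, much shorter than the 27.5 min of its transfer, so the addition is taken as near equilibrium, with first-phase target at K·A·B, where A is the starting material and K is 11 /M. First-phase target is drained at k_d = 4.14 × 10⁻⁴ /s, the sum of its transfer, decomposition and isomerisation constants, with the ways back neglected. B is then held steady where the supply k_T(B_c − B) meets the drain k_d·K·A·B. Here k_T is 4.2 × 10⁻⁴ /s, and B_c is the partition value of the second phase after an assumed mean draw of 0.100 M, namely 0.0517 M. With A as charged, B comes to 0.0163 M. A then falls pseudo-first-order with the apparent constant k_obs, equal to k_d·K·B, 0.268 /h.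

This gives a conversion of 65.7%. Of what drains, 31.4% goes to the second phase, and 6.16% stays as first-phase target, so the yield is 24.9%.

The forecast is higher on both, at 30% and 72%, holding that “conversion is limited by the slow transfer of reagent into the reaction phase and by the draining of target”.

The simulation gives 29.3% and 70.6%, so the forecast stands within its margin. In this flask, with each step taken net, B is made 1.17 times as fast as it is used at 1.19 h, and 1.06 times at 4.00 h. Put to use at 2.00 h, k_obs leaves 58.5% of the starting material, against 52.9% in the flask.

For the same flask read at 10 h, k_obs gives a conversion of 93.1%. The computed conversion is 91.0%.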